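The target at the end of these flasks is reckoned here from what its making uses up.

| setting | birch | elm | epsilon | theta | gamma |
|---|---|---|---|---|---|
| starting material | 0.16 M | 0.16 M | 0.16 M | 0.16 M | 0.16 M |
| coupling partner | 0.20 M | 0.32 M | 0.144 M | 0.144 M | 0.144 M |
| capture agent | 3.2 mM | 3.2 mM | 3.20 mM | 3.20 mM | 3.20 mM |
| free catalyst | 16 mM | 16 mM | 16 mM | 16 mM | 16 mM |
| temperature | −25 °C | 10 °C | −20 °C | 10 °C | 40 °C |
| remark | run made earlier | run made earlier |  |  |  |
| time |  |  | 2.5 min | 2.5 min | 2.5 min |

| run | time / s | target / % |
|---|---|---|
| birch | 10.0 | 50 |
| birch | 20.0 | 71 |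
| birch | 30.0 | 87 |
| birch | 50.0 | 98 |
| birch | 80.0 | 98 |
| birch | 90.0 | 99 |
| birch | 120 | 99 |
| elm | 10.0 | 103 |
| elm | 12.0 | 99 |
| elm | 15.0 | 101 |
| elm | 20.0 | 105 |
| elm | 25.0 | 100 |

(scatter of a reading: 2 percentage points)

- what was read earlier has a scatter of 2 percentage points, one standard deviation

* the flask that comes out highest in amount of target, in percent of the starting material charged, or "all alike" when all lie within 1.5 percentage points (epsilon / theta / gamma / all alike)
* target at the end, in percent of the starting material charged, epsilon
* target at the end, in percent of the starting material charged, theta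
* target at the end, in percent of the starting material charged, gamma

In birch, 99 % of the starting material stood as target at 120 s, made from a charge of 0.20 M coupling partner. That is a supply of 1.26 partner per target, room for one but not for two. The reckoning here therefore takes one coupling partner per target, which makes the partner the limiting reagent in epsilon, theta and gamma. There, 0.144 M over 0.16 M gives 90.0 %. This ratio of charged [coupling partner] to charged [starting material] is the partner ceiling, the end state expected once the partner is used.

The readings then order the times. On the first rung stands elm at 10 °C: its first reading, at 10.0 s, already shows 103 %, and later ones stay flat within the scatter. Next comes birch at −25 °C, with half of the starting material turned to target by 10.0 s, so both reactants are still present. Birch then shows 98 % by 50.0 s, and its target holds to the last reading. The asked 2.5 min is 3.00 times that birch time, and epsilon at −20 °C stands above the birch temperature, so all three flasks should spend most of the run resting at the ceiling. The capture agent could lower that by its 2.00 % of the starting material, but a scatter of 2 percentage points hides this in the runs. The reckoning stays at 90.0 % for each flask.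

The forecast says all alike: epsilon 89.5 % (85 % to 91 %), theta 89.5 % (86 % to 91.5 %) and gamma 89 % (80 % to 91.5 %). These central values lie slightly below the ceiling. The gamma range reaches lower, since at 40 °C “unseen decay or side reaction is possible”.

The flasks come out all alike: epsilon 90.0 %, theta 90.0 %, gamma 90.0 %.

    starting material + free catalyst ⇌ catalyst intermediate A (K = 480 L mol⁻¹, k = 6.74 L mol⁻¹ s⁻¹, Ea = 43.0 kJ mol⁻¹, ΔH = 0 kJ mol⁻¹)
    coupling partner + catalyst intermediate A → catalyst intermediate B (k = 1010 L mol⁻¹ s⁻¹, Ea = 37.0 kJ mol⁻¹)
    catalyst intermediate B → by-product + catalyst intermediate C (k = 20.0 s⁻¹, Ea = 63.0 kJ mol⁻¹)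
    catalyst intermediate C → free catalyst + target (k = 51.7 s⁻¹, Ea = 48.0 kJ mol⁻¹)
    capture agent + catalyst intermediate C → trapped intermediate (k = 6.76 L mol⁻¹ s⁻¹, Ea = 44.0 kJ mol⁻¹)
    (constants at −20 °C)

The falling level of coupling partner is the main reason: gamma gives 90.0 % as it stands and >99.9 % with that level held. At 2.50 min gamma has 0 % of its partner left, and its target sits on the ceiling of 90.0 %. A neighbour flask is gamma with 0.64 M of starting material; 0.144 M over that charge gives a ceiling of 22.5 %, and that neighbour flask ends at 22.5 %.

All runs are simulated for substances that don't exist; scatter was added.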